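Cuts: the C15 acetate; C8–OH/C8–C17 (back to an 8α,17-epoxide, a C8=CH2 alkene and an 8-ketone); C9–C11 (enolate alkylation with a five-carbon iodo ester); ring A at C1–C10 and C3–C4, both made in one operation.
Enabling feature: ring B (C5–C10) with the C10 methyl and, on C5, the gem-dimethyl carbon C4 is the carbon skeleton of verbenone, in which C4 is additionally tied to C7 in a cyclobutane; C10 is the enone β-carbon, and C4 leaves C7 as a tertiary cation once the ketone is activated.
Forward: (1R,5R)-verbenone takes up allyl at C10, then the C4–C7 cyclobutane bond is cleaved and the cation is caught by the allyl terminus (ring A on ring B); then C6=C7 enone, side chain on C9, saturation, C8=CH2, epoxide, hydride, acetate.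
Stereochemistry: C5 comes from verbenone; C10 from addition anti to the gem-dimethyl bridge (the trans ring fusion follows); C9 from equilibration next to the C8 ketone; C8 from α-face epoxidation and hydride opening; C13 from methyl hydrogen (R)-3-methylglutarate.

Key step: step 1

Assumption: (1R,5R)-(+)-verbenone and methyl hydrogen (R)-3-methylglutarate are bought enantiopure; bicyclic compounds are numbered as labdanes (C1–C10 decalin, C18–C20 methyls).

Step 1
Reactants: 1 (1R,5R)-verbenone; 2 allylmagnesium bromide
Product: 5 2α-iodo-8-(trimethylsilyloxy)-11,12,13,14,15,16,17-heptanorlabd-7-ene, via allylated silyl enol ether 3 (not isolated), via cis-4-allyl-4-methylnopinone 4 (not isolated)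
Conditions: CH2=CHCH2MgBr, CuBr·SMe2, Me3SiCl, THF, −78 °C; solvent change to CH2Cl2; Me3SiI, MeOH (1 equiv), −78 to 0 °C; Et3N
Reagents that add atoms: chlorotrimethylsilane C[Si](C)(C)Cl; iodotrimethylsilane C[Si](C)(C)I
Why: Proposed new method: allylcopper/Me3SiCl adds 1,4 to the enone of 1 from the face opposite the gem-dimethyl bridge, as organocopper reagents are known to do with verbenone, which makes C1–C10 and the quaternary C10 (methyl syn to the bridge) while C5 of 1 is carried through untouched. HI from Me3SiI/MeOH then protonates 3 at C9, and the O-silylated carbonyl of 4 draws off the electrons of the strained, π-aligned cyclobutane bond C7–C4, as in the known Lewis-acid and Me3SiI ring cleavage of nopinones, leaving a C7=C8 silyl enol ether and a tertiary cation at C4. What is new is that this cation, instead of eliminating or collecting iodide, is trapped by the allyl terminus C3 in a 6-endo-trig cation–olefin closure (closest known type: cyclization of tertiary cations onto vinyl groups with halide capture), which makes C3–C4 and ring A. Ring A closes through a chair in which C1 (α on C10) and C4 (β on C5) are both equatorial on ring B, so the fusion is trans (10β-CH3, 5α-H) with no further control element needed, and iodide enters C2 anti to the new bond (equatorial, 2α), a centre erased in step 6. The step needs 1,4- over 1,2-addition (copper and Me3SiCl), cleavage of C7–C4 and not C7–C6 (only the former gives a tertiary cation) and 6-endo over 5-exo closure (5-exo would need a primary cation).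

Step 2
Reactants: 5 2α-iodo-8-(trimethylsilyloxy)-heptanorlabd-7-ene
Product: 6 2α-iodo-11,12,13,14,15,16,17-heptanorlabd-6-en-8-one
Conditions: IBX, 4-methoxypyridine N-oxide, DMSO, rt
Reagents that add atoms: none
Why: Dehydrogenation of a silyl enol ether by IBX (a Saegusa-type oxidation without palladium, so the alkyl iodide is left alone) should place the enone at C6=C7 on the side fixed by step 1, which blocks C7 so that only C9 can be enolized next; no stereocenter is touched.

Step 3
Reactants: 7 methyl hydrogen (R)-3-methylglutarate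
Product: 8 (S)-4-methyltetrahydro-2H-pyran-2-one
Conditions: NaH, THF, 0 °C; LiBH4, rt; aq. HCl
Reagents that add atoms: none
Why: Chemoselective LiBH4 reduction of the ester beside the sodium carboxylate, then acid lactonization; the stereocenter is not involved, and reducing the ester end fixes which terminus becomes C11.

Step 4
Reactants: 8 (S)-4-methyltetrahydro-2H-pyran-2-one
Product: 9 methyl (R)-5-iodo-3-methylpentanoate
Conditions: Me3SiI, CH2Cl2, rt; then MeOH, rt
Reagents that add atoms: iodotrimethylsilane C[Si](C)(C)I; methanol CO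
Why: SN2 opening of the silyl-activated lactone by iodide at the O–CH2 carbon, then HI-catalysed Fischer esterification in methanol; the stereocenter is untouched.

Step 5
Reactants: 6 2α-iodo-heptanorlabd-6-en-8-one; 9 methyl (R)-5-iodo-3-methylpentanoate
Product: 10 methyl (13S)-2α-iodo-8-oxo-17-nor-9-epi-labd-6-en-15-oate
Conditions: LiN(iPr)2, THF, −78 °C; 9, HMPA, −78 to −20 °C
Reagents that add atoms: none
Why: Kinetic α′-deprotonation of the enone at C9 (the only enolizable position) and SN2 alkylation of the lithium enolate by the primary iodide make C9–C11; attack anti to the axial C10 methyl should give the 9α-alkyl epimer, which step 6 corrects.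

Step 6
Reactants: 10 methyl (13S)-2α-iodo-8-oxo-17-nor-9-epi-labd-6-en-15-oate
Product: 12 methyl (13S)-8-oxo-17-norlabdan-15-oate, via 9-epi keto ester 11 (not isolated)
Conditions: H2 (1 atm), Pd/C, Et3N, MeOH, rt; filter; NaOMe, rt
Reagents that add atoms: none
Why: Catalytic hydrogenation saturates the C6=C7 enone alkene and hydrogenolyses the secondary C–I bond in the presence of base; NaOMe then equilibrates C9 through the enolate to the equatorial 9β side chain (9α-H) of the trans-decalone.

Step 7
Reactants: 12 methyl (13S)-8-oxo-17-norlabdan-15-oate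
Product: 13 methyl (13S)-labd-8(17)-en-15-oate
Conditions: Ph3PCH3Br, NaN(SiMe3)2, THF, 0 °C to rt
Reagents that add atoms: methyltriphenylphosphonium bromide C[P+](c1ccccc1)(c1ccccc1)c1ccccc1.[Br-]
Why: Wittig methylenation; the ketone should react far faster than the methyl ester, and C9 stays in its thermodynamically set configuration.

Step 8
Reactants: 13 methyl (13S)-labd-8(17)-en-15-oate
Product: 14 methyl (13S)-8α,17-epoxylabdan-15-oate
Conditions: mCPBA, NaHCO3, CH2Cl2, 0 °C
Reagents that add atoms: 3-chloroperoxybenzoic acid OOC(=O)c1cccc(Cl)c1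
Why: Prilezhaev epoxidation; the peracid should reach the exocyclic alkene from the α-face because the β-face is screened by the 1,3-diaxial C10 methyl, which sets C8 with oxygen α.

Step 9
Reactants: 14 methyl (13S)-8α,17-epoxylabdan-15-oate
Product: 15 (13S)-labdane-8α,15-diol
Conditions: LiAlH4, THF, 0 °C to reflux
Reagents that add atoms: none
Why: Hydride opens the spiro-epoxide at the primary C17 (SN2), leaving the tertiary 8α-alcohol with C17 as the axial β-methyl, and reduces the ester to the C15 alcohol; the C8 configuration is that set in step 8.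

Step 10
Reactants: 15 (13S)-labdane-8α,15-diol
Product: 16 (13S)-8α-hydroxylabdan-15-yl acetate
Conditions: Ac2O, pyridine, rt
Reagents that add atoms: acetic anhydride CC(=O)OC(C)=O
Why: Acylation of the primary alcohol; the hindered tertiary C8 hydroxyl should not react under these conditions.

Compound list
1 | (1R,5R)-(+)-verbenone, (1R,5R)-4,6,6-trimethylbicyclo[3.1.1]hept-3-en-2-one | CC1=CC(=O)[C@@H]2C[C@H]1C2(C)C | starting material
2 | allylmagnesium bromide | C=CC[Mg]Br | starting material
3 | 4-allyl-4,6,6-trimethyl-2-(trimethylsilyloxy)bicyclo[3.1.1]hept-2-ene, allyl anti to the gem-dimethyl bridge, bridgeheads as in 1 | C=CC[C@]1(C)C=C(O[Si](C)(C)C)[C@@H]2C[C@H]1C2(C)C | intermediate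
4 | cis-4-allyl-4-methylnopinone, 4-allyl-4,6,6-trimethylbicyclo[3.1.1]heptan-2-one, allyl anti to the gem-dimethyl bridge | C=CC[C@]1(C)CC(=O)[C@@H]2C[C@H]1C2(C)C | intermediate
5 | 2α-iodo-8-(trimethylsilyloxy)-11,12,13,14,15,16,17-heptanorlabd-7-ene (trans-decalin, 5α-H, 10β-CH3, equatorial iodide) | C1[C@@]2(C)C[C@@H](I)CC(C)(C)[C@@H]2CC=C1O[Si](C)(C)C | intermediate
6 | 2α-iodo-11,12,13,14,15,16,17-heptanorlabd-6-en-8-one | O=C1C[C@@]2(C)C[C@@H](I)CC(C)(C)[C@@H]2C=C1 | intermediate
7 | methyl hydrogen (R)-3-methylglutarate, (3R)-5-methoxy-3-methyl-5-oxopentanoic acid | OC(=O)C[C@@H](C)CC(=O)OC | starting material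
8 | (S)-4-methyltetrahydro-2H-pyran-2-one | O=C1C[C@@H](C)CCO1 | intermediate
9 | methyl (R)-5-iodo-3-methylpentanoate | COC(=O)C[C@@H](C)CCI | intermediate
10 | methyl (13S)-2α-iodo-8-oxo-17-nor-9-epi-labd-6-en-15-oate (side chain 9α as expected from the alkylation) | COC(=O)C[C@@H](C)CC[C@H]1[C@@]2(C)C[C@@H](I)CC(C)(C)[C@@H]2C=CC1=O | intermediate
11 | methyl (13S)-8-oxo-17-nor-9-epi-labdan-15-oate | COC(=O)C[C@@H](C)CC[C@H]1[C@@]2(C)CCCC(C)(C)[C@@H]2CCC1=O | intermediate
12 | methyl (13S)-8-oxo-17-norlabdan-15-oate | COC(=O)C[C@@H](C)CC[C@@H]1[C@@]2(C)CCCC(C)(C)[C@@H]2CCC1=O | intermediate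
13 | methyl (13S)-labd-8(17)-en-15-oate | COC(=O)C[C@@H](C)CC[C@@H]1[C@@]2(C)CCCC(C)(C)[C@@H]2CCC1=C | intermediate
14 | methyl (13S)-8α,17-epoxylabdan-15-oate | COC(=O)C[C@@H](C)CC[C@@H]1[C@@]2(C)CCCC(C)(C)[C@@H]2CC[C@]13CO3 | intermediate
15 | (13S)-labdane-8α,15-diol | OCC[C@@H](C)CC[C@@H]1[C@@]2(C)CCCC(C)(C)[C@@H]2CC[C@@]1(C)O | intermediate
16 | (13S)-8α-hydroxylabdan-15-yl acetate | CC(=O)OCC[C@@H](C)CC[C@@H]1[C@@]2(C)CCCC(C)(C)[C@@H]2CC[C@@]1(C)O | target

Total step count: 10. Longest linear sequence: 8 (steps 1, 2, 5, 6, 7, 8, 9, 10 from verbenone).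

Steps most likely to fail

Step 1 (Proposed new method). The tertiary C4 cation may lose a proton or rest as the tertiary iodide faster than the vinyl group traps it. HI may add across the vinyl group, and the secondary C2 cation may rearrange before iodide capture. The fallback uses known reactions and closes ring A by a radical instead of a cation. It sets out from 1: addition of the organocopper reagent from [2-(1,3-dioxolan-2-yl)ethyl]MgBr and CuBr·SMe2 (Me3SiCl, then aqueous work-up) should give the acetal ketone F1. Deprotonation with LiN(iPr)2 (C9 is the only enolizable position of a nopinone) and alkylation with 9 should give the alkylated acetal ketone F2. Me3SiI (the established cyclobutane cleavage of 4,4-disubstituted nopinones), then DBU and dilute aqueous HCl should give the isopropenyl keto aldehyde F3. TsNHNH2 should give the aldehyde tosylhydrazone F4. Fe(acac)3/PhSiH3 in EtOH (hydrogen-atom transfer to the isopropenyl group, 6-exo addition of the tertiary C4 radical to the hydrazone carbon C3), then NaOMe/MeOH (loss of sulfinate and N2, equilibration of C9) comes back to the route at 12.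

Step 5. SN2 attack of the hindered C9 enolate (next to the quaternary C10) on the unactivated iodide may be outrun by proton transfer, O-alkylation or loss of HI from 9. The fallback sets out from 6: condensation with Me2NNH2 (AcOH cat.) should give the N,N-dimethylhydrazone F5. Its azaenolate (LiN(iPr)2, THF, 0 °C), a stronger carbon nucleophile, is alkylated by 9 to the alkylated hydrazone F6. Hydrolysis (aqueous CuCl2, THF, pH 7) comes back to the route at 10.

Step 8. Attack of the peracid on the β-face, or acid-promoted opening of the spiro-epoxide, would erode the C8 configuration. The fallback sets out from 13: Mukaiyama hydration (Co(acac)2, PhSiH3, O2, iPrOH) transfers a hydrogen atom to C17, and the tertiary C8 radical should take up O2 from the open α-face, giving the tertiary alcohol methyl (13S)-8α-hydroxylabdan-15-oate F7. LiAlH4 reduction of its ester as in step 9 comes back to the route at 15.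

Further compounds
F1 | step 1 | 4-[2-(1,3-dioxolan-2-yl)ethyl]-4,6,6-trimethylbicyclo[3.1.1]heptan-2-one, side chain anti to the gem-dimethyl bridge | O1CCOC1CC[C@]2(C)CC(=O)[C@@H]3C[C@H]2C3(C)C
F2 | step 1 | methyl (3S)-5-{4-[2-(1,3-dioxolan-2-yl)ethyl]-4,6,6-trimethyl-2-oxobicyclo[3.1.1]hept-3-yl}-3-methylpentanoate, C3 side chain anti to the bridge | COC(=O)C[C@@H](C)CC[C@@H]1C(=O)[C@@H]2C[C@@H](C2(C)C)[C@]1(C)CCC1OCCO1
F3 | step 1 | methyl (3S)-3-methyl-5-[2-methyl-6-oxo-2-(3-oxopropyl)-3-(prop-1-en-2-yl)cyclohexyl]pentanoate (ring carbons as C9, C10, C5 of the target) | COC(=O)C[C@@H](C)CC[C@H]1C(=O)CC[C@@H](C(C)=C)[C@]1(C)CCC=O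
F4 | step 1 | tosylhydrazone of the aldehyde of F3 | COC(=O)C[C@@H](C)CC[C@H]1C(=O)CC[C@@H](C(C)=C)[C@]1(C)CCC=NNS(=O)(=O)c1ccc(C)cc1
F5 | step 5 | N,N-dimethylhydrazone of 6 | CN(C)N=C1C[C@@]2(C)C[C@@H](I)CC(C)(C)[C@@H]2C=C1
F6 | step 5 | N,N-dimethylhydrazone of 10 | COC(=O)C[C@@H](C)CC[C@H]1[C@@]2(C)C[C@@H](I)CC(C)(C)[C@@H]2C=CC1=NN(C)C
F7 | step 8 | methyl (13S)-8α-hydroxylabdan-15-oate | COC(=O)C[C@@H](C)CC[C@@H]1[C@@]2(C)CCCC(C)(C)[C@@H]2CC[C@@]1(C)O
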